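Ring C is opened at C4–C4a and O1–C2. The cut rests on the placement of C4a in ring A: it lies between the oxygen-bearing carbons C5 and C8a and para to C7, whose oxygen carries the gallate, so a phloroglucinol silylated on one oxygen reacts at the carbon between its two free hydroxyls and either hydroxyl can become O1. In one operation a phenylboronic acid-templated condensation joins that carbon to the aldehyde carbon of a (Z)-2-ethoxy-3-arylpropenal (C4, C3, C2, ring B) and the vinyl ortho-quinone methide formed electrocyclises to the 3-ethoxy-2H-chromene. Enol ether hydrolysis and one dynamic kinetic transfer hydrogenation then set C2 and C3 cis.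

Key step: step 5

Remark 1: The enol oxygen at C3 is carried as an ethyl ether and not as a benzyl ether; this alkyl group is lost on hydrolysis, phosphonate 2 is a stock reagent, and the skeletons of both key-step partners and of the chromene are unchanged.
Remark 2: Aldehyde 1, phosphonate 2 and acid 15 are taken as catalogue compounds; 1 and 15 are otherwise one benzylation away from 3,4,5-trihydroxybenzaldehyde and methyl gallate.
Remark 3: The (R,R) hand of the ligand in step 8 is assigned by analogy, with the C2 side of the ketone taken as the large aryl-bearing group; both antipodes are stock items, and the (S,S) complex is used if the first run shows the opposite sense.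

Step 1
Reactants: 1 3,4,5-tris(benzyloxy)benzaldehyde; 2 ethyl 2-(diethoxyphosphoryl)-2-ethoxyacetate
Product: 3 ethyl (Z)-2-ethoxy-3-[3,4,5-tris(benzyloxy)phenyl]prop-2-enoate
Conditions: NaH, THF, 0 °C to rt
Reagents that add atoms: none
Why: Horner–Wadsworth–Emmons olefination of a non-enolisable aryl aldehyde with the sodium salt of an α-alkoxy phosphonoacetate should favour the Z ester (aryl trans to the ester group), and any E isomer is removed by chromatography.

Step 2
Reactants: 3 ethyl (Z)-2-ethoxy-3-[3,4,5-tris(benzyloxy)phenyl]prop-2-enoate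
Product: 4 (Z)-2-ethoxy-3-[3,4,5-tris(benzyloxy)phenyl]prop-2-en-1-ol
Conditions: i-Bu2AlH (2.3 equiv), CH2Cl2, −78 °C
Reagents that add atoms: none
Why: 1,2-Reduction of a conjugated ester with i-Bu2AlH stops at the allylic alcohol and does not touch the enol ether, the alkene geometry or the benzyl ethers.

Step 3
Reactants: 4 (Z)-2-ethoxy-3-[3,4,5-tris(benzyloxy)phenyl]prop-2-en-1-ol
Product: 5 (Z)-2-ethoxy-3-[3,4,5-tris(benzyloxy)phenyl]prop-2-enal
Conditions: MnO2 (excess), CH2Cl2, rt
Reagents that add atoms: none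
Why: Allylic oxidation with MnO2 is selective for the activated allylic alcohol and runs under neutral conditions, so the acid-labile enol ether and the Z geometry should be retained.

Step 4
Reactants: 6 phloroglucinol (benzene-1,3,5-triol, 3 equiv)
Product: 7 5-(triisopropylsilyloxy)benzene-1,3-diol
Conditions: TIPSCl (1 equiv), imidazole, DMF, 0 °C to rt
Reagents that add atoms: triisopropylsilyl chloride, CC(C)[Si](Cl)(C(C)C)C(C)C
Why: Statistical monosilylation of a threefold symmetric triol, in which the excess of 6 suppresses double silylation, unreacted 6 is washed out with water and any bis-ether is separated by chromatography.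

Step 5
Reactants: 7 5-(triisopropylsilyloxy)benzene-1,3-diol (1.3 equiv); 5 (Z)-2-ethoxy-3-[3,4,5-tris(benzyloxy)phenyl]prop-2-enal
Product: 10 racemic 3-ethoxy-7-(triisopropylsilyloxy)-2-[3,4,5-tris(benzyloxy)phenyl]-2H-chromen-5-ol, via benzodioxaborinine 8 (not isolated), via vinyl ortho-quinone methide 9 (not isolated)
Conditions: PhB(OH)2 (1.2 equiv), EtCO2H (cat.), toluene, reflux, Dean–Stark
Reagents that add atoms: none
Why: Phenylboronic acid esterifies a phenolic OH of 7 and binds the aldehyde of 5, so that the ring carbon between the two hydroxyls (the future C4a) adds to the carbonyl carbon (C4) through a six-membered boron-bridged transition state and gives benzodioxaborinine 8; at reflux 8 expels PhBO in a retro-hetero-Diels–Alder-type fragmentation and leaves the oxatriene 9, whose thermally allowed disrotatory oxa-6π electrocyclisation forms O1–C2. The closest known reaction type is the phenylboronic acid-mediated condensation of phenols with α,β-unsaturated aldehydes to 2H-chromenes, a formal (3+3) annulation made up of ortho-hydroxyalkylation and ortho-quinone methide electrocyclisation. Ring C is closed by the 6π electrocyclisation, and the transient dioxaborinine ring by the templated aldol-type C–C bond formation. The only new stereocentre, C2, arises without control and 10 is racemic, which is accepted because C2 is made epimerisable in step 7 and fixed in step 8. The step needs regioselectivity for the carbon flanked by the two hydroxyls over the two carbons beside the silyl ether, which the bulk of the TIPS group and the delivery of the aldehyde to this same carbon from either hydroxyl should secure, and 1,2- over 1,4-addition, which the boron tether enforces. The Z enal places ring B on the outside of the closing triene, and azeotropic removal of water protects the enol ether.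

Step 6
Reactants: 10 racemic 3-ethoxy-7-(triisopropylsilyloxy)-2-[3,4,5-tris(benzyloxy)phenyl]-2H-chromen-5-ol
Product: 11 racemic 5-benzyloxy-3-ethoxy-7-(triisopropylsilyloxy)-2-[3,4,5-tris(benzyloxy)phenyl]-2H-chromene
Conditions: BnBr, K2CO3, acetone, 50 °C
Reagents that add atoms: benzyl bromide, BrCc1ccccc1
Why: Williamson ether synthesis on the only free phenol under mild carbonate conditions, to which the aryl TIPS ether, the enol ether and the chromene are stable.

Step 7
Reactants: 11 racemic 5-benzyloxy-3-ethoxy-7-(triisopropylsilyloxy)-2-[3,4,5-tris(benzyloxy)phenyl]-2H-chromene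
Product: 12 racemic 5-benzyloxy-7-(triisopropylsilyloxy)-2-[3,4,5-tris(benzyloxy)phenyl]chroman-3-one
Conditions: 1 M aq. HCl, THF, rt, argon; used crude
Reagents that add atoms: water, O
Why: Acid-catalysed enol ether hydrolysis (protonation at C4, addition of water to the C3 oxocarbenium ion, loss of ethanol) runs under conditions that aryl TIPS and benzyl ethers tolerate, and the configurational lability that C2 gains is wanted for step 8.

Step 8
Reactants: 12 racemic 5-benzyloxy-7-(triisopropylsilyloxy)-2-[3,4,5-tris(benzyloxy)phenyl]chroman-3-one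
Product: 13 (2R,3R)-5-benzyloxy-7-(triisopropylsilyloxy)-2-[3,4,5-tris(benzyloxy)phenyl]chroman-3-ol (2,3-cis)
Conditions: RuCl[(R,R)-TsDPEN](p-cymene) (2 mol%), HCO2H/Et3N (5:2), DMF, 30 °C, argon
Reagents that add atoms: none
Why: Noyori asymmetric transfer hydrogenation with dynamic kinetic resolution, in which C2–H (benzylic, α to O1 and to the ketone) should epimerise through the enol faster than reduction, the hydride formed from RuCl[(R,R)-TsDPEN](p-cymene) should reduce one ketone enantiomer preferentially and so set C3 (R) under catalyst control, and hydride delivery anti to the pseudo-equatorial 2-aryl group places the hydroxyl cis to ring B and so fixes C2 (R).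

Step 9
Reactants: 13 (2R,3R)-5-benzyloxy-7-(triisopropylsilyloxy)-2-[3,4,5-tris(benzyloxy)phenyl]chroman-3-ol
Product: 14 (2R,3R)-5-benzyloxy-2-[3,4,5-tris(benzyloxy)phenyl]chroman-3,7-diol
Conditions: Bu4NF (1.1 equiv), AcOH (1.1 equiv), THF, 0 °C
Reagents that add atoms: none
Why: Fluoride-mediated cleavage of the aryl silyl ether, driven by Si–F bond formation and buffered with acetic acid so that the phenoxide is protonated at once, leaves the benzyl ethers, the secondary alcohol and both stereocentres untouched.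

Step 10
Reactants: 15 3,4,5-tris(benzyloxy)benzoic acid
Product: 16 3,4,5-tris(benzyloxy)benzoyl chloride
Conditions: (COCl)2, DMF (cat.), CH2Cl2, 0 °C to rt; evaporate
Reagents that add atoms: oxalyl chloride, ClC(=O)C(=O)Cl
Why: Acid chloride formation through the chloroiminium (Vilsmeier-type) species is standard for alkoxybenzoic acids, spares benzyl ethers and gives only gaseous by-products.

Step 11
Reactants: 14 (2R,3R)-5-benzyloxy-2-[3,4,5-tris(benzyloxy)phenyl]chroman-3,7-diol; 16 3,4,5-tris(benzyloxy)benzoyl chloride (1.05 equiv)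
Product: 17 (2R,3R)-5-benzyloxy-3-hydroxy-2-[3,4,5-tris(benzyloxy)phenyl]chroman-7-yl 3,4,5-tris(benzyloxy)benzoate
Conditions: Et3N, CH2Cl2, −20 to 0 °C, no DMAP
Reagents that add atoms: none
Why: Chemoselective Einhorn-type O-acylation of a phenol beside an alcohol, in which only the phenol is acidic enough to be activated by Et3N, while the hindered axial 3-hydroxyl would need a nucleophilic catalyst that is left out.

Step 12
Reactants: 17 (2R,3R)-5-benzyloxy-3-hydroxy-2-[3,4,5-tris(benzyloxy)phenyl]chroman-7-yl 3,4,5-tris(benzyloxy)benzoate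
Product: 18 epigallocatechin 7-O-gallate [(2R,3R)-3,5-dihydroxy-2-(3,4,5-trihydroxyphenyl)chroman-7-yl 3,4,5-trihydroxybenzoate]
Conditions: H2 (1 atm), Pd(OH)2/C, THF/EtOAc, rt; filtration under argon
Reagents that add atoms: none
Why: Catalytic hydrogenolysis cleaves all seven benzyl ethers under neutral conditions in a non-nucleophilic solvent, while the aryl ester, the cyclic C2–O1 ether and the two stereocentres should not be affected.

Compound list

1 | 3,4,5-tris(benzyloxy)benzaldehyde | O=Cc1cc(OCc2ccccc2)c(OCc2ccccc2)c(OCc2ccccc2)c1 | starting material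
2 | ethyl 2-(diethoxyphosphoryl)-2-ethoxyacetate | CCOC(=O)C(OCC)P(=O)(OCC)OCC | starting material
3 | ethyl (Z)-2-ethoxy-3-[3,4,5-tris(benzyloxy)phenyl]prop-2-enoate | CCOC(=O)/C(OCC)=C/c1cc(OCc2ccccc2)c(OCc2ccccc2)c(OCc2ccccc2)c1 | intermediate
4 | (Z)-2-ethoxy-3-[3,4,5-tris(benzyloxy)phenyl]prop-2-en-1-ol | OC/C(OCC)=C/c1cc(OCc2ccccc2)c(OCc2ccccc2)c(OCc2ccccc2)c1 | intermediate
5 | (Z)-2-ethoxy-3-[3,4,5-tris(benzyloxy)phenyl]prop-2-enal | O=C/C(OCC)=C/c1cc(OCc2ccccc2)c(OCc2ccccc2)c(OCc2ccccc2)c1 | intermediate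
6 | phloroglucinol | Oc1cc(O)cc(O)c1 | starting material
7 | 5-(triisopropylsilyloxy)benzene-1,3-diol | CC(C)[Si](Oc1cc(O)cc(O)c1)(C(C)C)C(C)C | intermediate
8 | racemic 4-[(Z)-1-ethoxy-2-[3,4,5-tris(benzyloxy)phenyl]ethenyl]-2-phenyl-7-(triisopropylsilyloxy)-4H-1,3,2-benzodioxaborinin-5-ol | CC(C)[Si](Oc1cc(O)c2c(c1)OB(c1ccccc1)OC2/C(OCC)=C/c1cc(OCc2ccccc2)c(OCc2ccccc2)c(OCc2ccccc2)c1)(C(C)C)C(C)C | intermediate
9 | (6Z)-6-[(2Z)-2-ethoxy-3-[3,4,5-tris(benzyloxy)phenyl]prop-2-en-1-ylidene]-5-hydroxy-3-(triisopropylsilyloxy)cyclohexa-2,4-dien-1-one | O=C1C=C(O[Si](C(C)C)(C(C)C)C(C)C)C=C(O)/C1=C/C(OCC)=C/c1cc(OCc2ccccc2)c(OCc2ccccc2)c(OCc2ccccc2)c1 | intermediate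
10 | racemic 3-ethoxy-7-(triisopropylsilyloxy)-2-[3,4,5-tris(benzyloxy)phenyl]-2H-chromen-5-ol | CC(C)[Si](Oc1cc(O)c2c(c1)OC(c1cc(OCc3ccccc3)c(OCc3ccccc3)c(OCc3ccccc3)c1)C(OCC)=C2)(C(C)C)C(C)C | intermediate
11 | racemic 5-benzyloxy-3-ethoxy-7-(triisopropylsilyloxy)-2-[3,4,5-tris(benzyloxy)phenyl]-2H-chromene | CC(C)[Si](Oc1cc(OCc3ccccc3)c2c(c1)OC(c1cc(OCc3ccccc3)c(OCc3ccccc3)c(OCc3ccccc3)c1)C(OCC)=C2)(C(C)C)C(C)C | intermediate
12 | racemic 5-benzyloxy-7-(triisopropylsilyloxy)-2-[3,4,5-tris(benzyloxy)phenyl]chroman-3-one | CC(C)[Si](Oc1cc(OCc3ccccc3)c2c(c1)OC(c1cc(OCc3ccccc3)c(OCc3ccccc3)c(OCc3ccccc3)c1)C(=O)C2)(C(C)C)C(C)C | intermediate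
13 | (2R,3R)-5-benzyloxy-7-(triisopropylsilyloxy)-2-[3,4,5-tris(benzyloxy)phenyl]chroman-3-ol | CC(C)[Si](Oc1cc(OCc3ccccc3)c2c(c1)O[C@H](c1cc(OCc3ccccc3)c(OCc3ccccc3)c(OCc3ccccc3)c1)[C@H](O)C2)(C(C)C)C(C)C | intermediate
14 | (2R,3R)-5-benzyloxy-2-[3,4,5-tris(benzyloxy)phenyl]chroman-3,7-diol | Oc1cc(OCc3ccccc3)c2c(c1)O[C@H](c1cc(OCc3ccccc3)c(OCc3ccccc3)c(OCc3ccccc3)c1)[C@H](O)C2 | intermediate
15 | 3,4,5-tris(benzyloxy)benzoic acid | OC(=O)c1cc(OCc2ccccc2)c(OCc2ccccc2)c(OCc2ccccc2)c1 | starting material
16 | 3,4,5-tris(benzyloxy)benzoyl chloride | ClC(=O)c1cc(OCc2ccccc2)c(OCc2ccccc2)c(OCc2ccccc2)c1 | intermediate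
17 | (2R,3R)-5-benzyloxy-3-hydroxy-2-[3,4,5-tris(benzyloxy)phenyl]chroman-7-yl 3,4,5-tris(benzyloxy)benzoate | O=C(Oc1cc(OCc3ccccc3)c2c(c1)O[C@H](c1cc(OCc3ccccc3)c(OCc3ccccc3)c(OCc3ccccc3)c1)[C@H](O)C2)c1cc(OCc2ccccc2)c(OCc2ccccc2)c(OCc2ccccc2)c1 | intermediate
18 | epigallocatechin 7-O-gallate, (2R,3R) | O=C(Oc1cc(O)c2c(c1)O[C@H](c1cc(O)c(O)c(O)c1)[C@H](O)C2)c1cc(O)c(O)c(O)c1 | target

Total step count: 12. Longest linear sequence: 10 steps (steps 1, 2, 3, 5, 6, 7, 8, 9, 11 and 12).

Steps most likely to fail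

Step 5. The enol ether may be hydrolysed by the hot carboxylic acid before or after ring closure, or the α-substituted aldehyde may condense so slowly that the electron-rich phenol decomposes or reacts twice. The fallback brings in the C3 oxygen after ring closure instead of carrying it in the enal; it sets out from 1 and 7 and comes back at 12. Aldehyde 1 would be homologated by a Wittig reaction with Ph3P=CHCHO (toluene, 80 °C) to (E)-3-[3,4,5-tris(benzyloxy)phenyl]prop-2-enal F1. With 7 under the conditions of step 5, this plain cinnamaldehyde should give racemic 7-(triisopropylsilyloxy)-2-[3,4,5-tris(benzyloxy)phenyl]-2H-chromen-5-ol F2. Benzylation (BnBr, K2CO3, acetone) would give racemic 5-benzyloxy-7-(triisopropylsilyloxy)-2-[3,4,5-tris(benzyloxy)phenyl]-2H-chromene F3. Hydroboration–oxidation (BH3·SMe2, THF, 0 °C; then NaBO3·4H2O, H2O) should place the hydroxyl at C3, anti to ring B, and give racemic 2,3-trans-5-benzyloxy-7-(triisopropylsilyloxy)-2-[3,4,5-tris(benzyloxy)phenyl]chroman-3-ol F4. Dess–Martin oxidation (NaHCO3, CH2Cl2) then returns to the route at ketone 12.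

Step 8. Epimerisation at C2 may be slower than hydride transfer, or the catalyst may discriminate poorly between the two ketone enantiomers because no aryl group sits directly on the carbonyl; either would erode enantiomeric purity or give trans alcohol. The fallback replaces catalytic dynamic resolution by substrate-controlled reduction, physical resolution and recycling; it sets out from 12 and comes back at 13. Ketone 12 would be reduced with LiBH(s-Bu)3 (THF, −78 °C), which should attack anti to ring B and give the racemic cis alcohol, that is 13 together with its mirror image (2S,3S)-5-benzyloxy-7-(triisopropylsilyloxy)-2-[3,4,5-tris(benzyloxy)phenyl]chroman-3-ol F5. Preparative chromatography on a chiral stationary phase separates the two, and F5 is oxidised back to 12 with Dess–Martin periodinane and recycled.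

Step 11. Acyl transfer to the 3-hydroxyl may compete with acylation of the phenol and give mixtures of mono- and diesters. The fallback masks the 3-hydroxyl with a group that the final hydrogenolysis removes; it sets out from 13 and comes back at 18. Alcohol 13 would be benzylated (NaH, BnBr, Bu4NI, THF/DMF, 0 °C) to (2R,3R)-3,5-bis(benzyloxy)-7-(triisopropylsilyloxy)-2-[3,4,5-tris(benzyloxy)phenyl]chromane F6. Desilylation (Bu4NF, AcOH, THF) would give (2R,3R)-3,5-bis(benzyloxy)-2-[3,4,5-tris(benzyloxy)phenyl]chroman-7-ol F7. Acylation with 16 (Et3N, DMAP, CH2Cl2), now without any selectivity demand, would give (2R,3R)-3,5-bis(benzyloxy)-2-[3,4,5-tris(benzyloxy)phenyl]chroman-7-yl 3,4,5-tris(benzyloxy)benzoate F8. Hydrogenolysis of its eight benzyl ethers (H2, Pd(OH)2/C, THF/EtOAc) gives target 18.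

Further compounds

F1 | step 5 | (E)-3-[3,4,5-tris(benzyloxy)phenyl]prop-2-enal | O=C/C=C/c1cc(OCc2ccccc2)c(OCc2ccccc2)c(OCc2ccccc2)c1
F2 | step 5 | racemic 7-(triisopropylsilyloxy)-2-[3,4,5-tris(benzyloxy)phenyl]-2H-chromen-5-ol | CC(C)[Si](Oc1cc(O)c2c(c1)OC(c1cc(OCc3ccccc3)c(OCc3ccccc3)c(OCc3ccccc3)c1)C=C2)(C(C)C)C(C)C
F3 | step 5 | racemic 5-benzyloxy-7-(triisopropylsilyloxy)-2-[3,4,5-tris(benzyloxy)phenyl]-2H-chromene | CC(C)[Si](Oc1cc(OCc3ccccc3)c2c(c1)OC(c1cc(OCc3ccccc3)c(OCc3ccccc3)c(OCc3ccccc3)c1)C=C2)(C(C)C)C(C)C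
F4 | step 5 | racemic 2,3-trans-5-benzyloxy-7-(triisopropylsilyloxy)-2-[3,4,5-tris(benzyloxy)phenyl]chroman-3-ol, drawn as the (2R,3S) enantiomer | CC(C)[Si](Oc1cc(OCc3ccccc3)c2c(c1)O[C@H](c1cc(OCc3ccccc3)c(OCc3ccccc3)c(OCc3ccccc3)c1)[C@@H](O)C2)(C(C)C)C(C)C
F5 | step 8 | (2S,3S)-5-benzyloxy-7-(triisopropylsilyloxy)-2-[3,4,5-tris(benzyloxy)phenyl]chroman-3-ol | CC(C)[Si](Oc1cc(OCc3ccccc3)c2c(c1)O[C@@H](c1cc(OCc3ccccc3)c(OCc3ccccc3)c(OCc3ccccc3)c1)[C@@H](O)C2)(C(C)C)C(C)C
F6 | step 11 | (2R,3R)-3,5-bis(benzyloxy)-7-(triisopropylsilyloxy)-2-[3,4,5-tris(benzyloxy)phenyl]chromane | CC(C)[Si](Oc1cc(OCc3ccccc3)c2c(c1)O[C@H](c1cc(OCc3ccccc3)c(OCc3ccccc3)c(OCc3ccccc3)c1)[C@H](OCc1ccccc1)C2)(C(C)C)C(C)C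
F7 | step 11 | (2R,3R)-3,5-bis(benzyloxy)-2-[3,4,5-tris(benzyloxy)phenyl]chroman-7-ol | Oc1cc(OCc3ccccc3)c2c(c1)O[C@H](c1cc(OCc3ccccc3)c(OCc3ccccc3)c(OCc3ccccc3)c1)[C@H](OCc1ccccc1)C2
F8 | step 11 | (2R,3R)-3,5-bis(benzyloxy)-2-[3,4,5-tris(benzyloxy)phenyl]chroman-7-yl 3,4,5-tris(benzyloxy)benzoate | O=C(Oc1cc(OCc3ccccc3)c2c(c1)O[C@H](c1cc(OCc3ccccc3)c(OCc3ccccc3)c(OCc3ccccc3)c1)[C@H](OCc1ccccc1)C2)c1cc(OCc2ccccc2)c(OCc2ccccc2)c(OCc2ccccc2)c1
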